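**Retrosynthetic overview**

- Numbering: C1 is the carboxyl carbon, C2 its CH2, C3 the hemiketal carbon (bonded to O2), C4 the ring CHMe, C5 the ring CH2, C6 the peroxy carbon (bonded to O1), C7 the side-chain CH2 and C8 the side-chain CHMe.
- The route rests on the 1,2-dioxane ring O1–O2–C3–C4–C5–C6. C3 and C6 are joined through C4–C5, so taking out O1–O2 and bonding C3 to C6 leaves a cyclobutanol (cyclobutanol C1 = C3, C2 = C6, C4 = C4). That cyclobutanol is the methyl acetate adduct of a 2,2,4-trisubstituted cyclobutanone.
- Key disconnection: C6–O1 and O2–C3, both made when Co(acac)2 and O2 expand the cyclobutanol. The cyclobutane ring is formed first (cyclopropylide spiroannulation of a methyl ketone) and the dioxane ring second.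
- Stereocentres: C8 comes from (R)-citronellal. C4 is set by SAMP-hydrazone methylation at the only enolisable carbon of the cyclobutanone. C6 forms unselectively and its epimers are separated. C3 is a hemiketal under thermodynamic control.
- The methyl ketone comes from citronellal by MeMgBr addition, oxidation, ozonolysis, Wittig chain extension with the ylide from (5-bromopentyl)benzene, and hydrogenation. The last step is ester hydrolysis.

Key step: step 12

Assumption: methylation of the SAMP azaenolate is taken to follow the usual sense for cyclic ketones (SAMP and cyclohexanone give the (R)-2-methyl ketone), which corresponds to (4R) here; if a test alkylation shows the opposite sense, the enantiomeric auxiliary RAMP is used.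

**Route**

Step 1
Reactants: 1 (R)-citronellal, (3R)-3,7-dimethyloct-6-enal
Product: 2 (4R)-4,8-dimethylnon-7-en-2-ol (both C2 epimers)
Conditions: MeMgBr, Et2O, 0 °C; then H2O/aq. NH4Cl
Reagents that add atoms: methylmagnesium bromide, C[Mg]Br
Why: Grignard addition to the aldehyde should give the secondary alcohol; the new carbinol centre forms unselectively but is removed in step 2, and the methyl-bearing centre (later C8) is not touched.

Step 2
Reactants: 2 (4R)-4,8-dimethylnon-7-en-2-ol
Product: 3 (4R)-4,8-dimethylnon-7-en-2-one
Conditions: Dess–Martin periodinane, CH2Cl2, 0 °C → rt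
Reagents that add atoms: none
Why: Dess–Martin oxidation of a secondary alcohol to the methyl ketone under near-neutral conditions that leave the trisubstituted alkene alone.

Step 3
Reactants: 3 (4R)-4,8-dimethylnon-7-en-2-one
Product: 4 (4R)-4-methyl-6-oxoheptanal
Conditions: O3, CH2Cl2/MeOH, −78 °C; then Me2S, −78 °C → rt; used crude
Reagents that add atoms: ozone, [O-][O+]=O
Why: Ozonolysis with reductive work-up cleaves the only C=C bond to the aldehyde and acetone; the ketone is inert and the stereocentre, β to both carbonyls, cannot epimerise.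

Step 4
Reactants: 5 (5-bromopentyl)benzene
Product: 6 triphenyl(5-phenylpentyl)phosphonium bromide
Conditions: PPh3, MeCN, reflux
Reagents that add atoms: triphenylphosphine, c1ccc(cc1)P(c1ccccc1)c1ccccc1
Why: SN2 quaternisation of triphenylphosphine by an unhindered primary bromide.

Step 5
Reactants: 4 (4R)-4-methyl-6-oxoheptanal; 6 triphenyl(5-phenylpentyl)phosphonium bromide
Product: 8 (4R,7Z)-4-methyl-12-phenyldodec-7-en-2-one, via phosphorus ylide 7 (not isolated)
Conditions: NaN(SiMe3)2, THF, 0 °C; then 4, −78 °C → rt
Reagents that add atoms: none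
Why: Wittig olefination in which the unstabilised ylide should take the aldehyde far faster than the methyl ketone at −78 °C; the mainly Z alkene geometry is irrelevant because the double bond is hydrogenated next.

Step 6
Reactants: 8 (4R,7Z)-4-methyl-12-phenyldodec-7-en-2-one
Product: 9 (4R)-4-methyl-12-phenyldodecan-2-one
Conditions: H2 (1 atm), 10% Pd/C, EtOAc, rt
Reagents that add atoms: none
Why: Heterogeneous hydrogenation of a disubstituted alkene; the ketone and the phenyl ring are not reduced at 1 atm.

Step 7
Reactants: 9 (4R)-4-methyl-12-phenyldodecan-2-one; 10 cyclopropyldiphenylsulfonium tetrafluoroborate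
Product: 12 2-methyl-2-[(2R)-2-methyl-10-phenyldecyl]cyclobutan-1-one (both C2 epimers), via oxaspiropentane 11 (not isolated)
Conditions: KOH, DMSO, rt; then 1 M aq. HBF4, Et2O
Reagents that add atoms: none
Why: Trost spiroannulation: the cyclopropylide, formed reversibly by KOH in DMSO so that the enolisable ketone is tolerated, adds to the carbonyl to give the oxaspiropentane, and acid opens it to the tertiary cyclopropylcarbinyl cation whose ring bond migrates to give the 2,2-disubstituted cyclobutanone; both C2 epimers form, which is harmless because this carbon later becomes the planar C6 radical.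

Step 8
Reactants: 12 2-methyl-2-[(2R)-2-methyl-10-phenyldecyl]cyclobutan-1-one
Product: 13 SAMP hydrazone of 12, (2S)-2-(methoxymethyl)-N-{2-methyl-2-[(2R)-2-methyl-10-phenyldecyl]cyclobutylidene}pyrrolidin-1-amine (amino group turned toward the ring CH2)
Conditions: SAMP, cyclohexane, 4 Å MS, 60 °C
Reagents that add atoms: (S)-1-amino-2-(methoxymethyl)pyrrolidine (SAMP), COC[C@@H]1CCCN1N
Why: Condensation of the strained, electrophilic cyclobutanone with the hydrazine gives the hydrazone, with the pyrrolidine on the side away from the quaternary carbon.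

Step 9
Reactants: 13 SAMP hydrazone of 12
Product: 15 SAMP hydrazone of (4R)-2,4-dimethyl-2-[(2R)-2-methyl-10-phenyldecyl]cyclobutan-1-one, via lithium azaenolate 14 (not isolated)
Conditions: LiN(iPr)2, THF, 0 °C; then MeI, −95 °C → rt
Reagents that add atoms: iodomethane, CI
Why: Enders SAMP-hydrazone alkylation: only C4 can be deprotonated because C2 is quaternary, and the lithium azaenolate, chelated by the methoxymethyl group, should be methylated on one face under auxiliary control to give (4R) in both C2 epimers.

Step 10
Reactants: 15 SAMP hydrazone of the (4R)-methylated cyclobutanone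
Product: 16 (4R)-2,4-dimethyl-2-[(2R)-2-methyl-10-phenyldecyl]cyclobutan-1-one (both C2 epimers)
Conditions: sat. aq. oxalic acid, Et2O, rt
Reagents that add atoms: water, O
Why: Mild two-phase oxalic acid hydrolysis of the hydrazone should free the ketone without enolising the new α-centre C4, and sends the auxiliary to the aqueous phase for recovery.

Step 11
Reactants: 16 (4R)-2,4-dimethyl-2-[(2R)-2-methyl-10-phenyldecyl]cyclobutan-1-one; 17 methyl acetate
Product: 19 methyl 2-[(4R)-1-hydroxy-2,4-dimethyl-2-[(2R)-2-methyl-10-phenyldecyl]cyclobutyl]acetate (mixture at C1 and C2), via lithium enolate of methyl acetate 18 (not isolated)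
Conditions: LiN(iPr)2, MeOAc, THF, −78 °C; then 16, −78 °C; AcOH quench at −78 °C
Reagents that add atoms: none
Why: Aldol addition of the lithium ester enolate to the cyclobutanone; strain relief on rehybridisation should make 1,2-addition faster than enolisation at −78 °C so that C4 is kept, and the carbinol configuration is irrelevant because C1 becomes the C3 ketone.

Step 12
Reactants: 19 methyl 2-[(4R)-1-hydroxy-2,4-dimethyl-2-[(2R)-2-methyl-10-phenyldecyl]cyclobutyl]acetate; 20 dioxygen
Product: 22 methyl 2-[(3S,4R,6S)-3-hydroxy-4,6-dimethyl-6-[(2R)-2-methyl-10-phenyldecyl]-1,2-dioxan-3-yl]acetate, via open-chain hydroperoxy ketone 21 (not isolated)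
Conditions: Co(acac)2 (20 mol%), O2 (1 atm), CH2Cl2, rt; chromatography on SiO2 to remove the (6R) epimer
Reagents that add atoms: none
Why: Co(acac)2 is oxidised by O2 to a trivalent cobalt species that exchanges with the tertiary alcohol; homolysis of the cobalt alkoxide gives the cyclobutyloxy radical, β-scission of the strained C3–C6 bond (cyclobutanol C1–C2) gives the tertiary C6 radical, triplet O2 adds (C6–O1), and the peroxyl radical is reduced to hydroperoxide 21 with return of divalent cobalt. The closest known reaction type is this same cobalt-catalysed aerobic oxidative ring expansion of cyclobutanols to 1,2-dioxan-3-ols, a relative of the cyclopropanol to 1,2-dioxolan-3-ol oxidation. The 1,2-dioxane closes by 6-exo-trig attack of the hydroperoxide oxygen on the C3 ketone (O2–C3). C6 is created at a planar radical with no useful bias from the 1,3-related C4, so both C6 epimers are expected and the (6S) isomer is isolated by chromatography; C3 is a hemiketal in ring–chain equilibrium and should settle as (3S), with OH axial (anomeric effect) and CH2CO2Me equatorial and trans to the equatorial C4 methyl. The step needs scission toward C6 and not toward C4 or with loss of the CH2CO2Me radical; the tertiary radical, the release of about 26 kcal/mol of ring strain and the unfavourable polarity of an electrophilic ester-substituted radical should secure this. C4 and C8 take no part in the radical events, and the closed hemiketal keeps the β-keto ester, and with it the α-hydrogen at C4, masked.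

Step 13
Reactants: 22 methyl 2-[(3S,4R,6S)-3-hydroxy-4,6-dimethyl-6-[(2R)-2-methyl-10-phenyldecyl]-1,2-dioxan-3-yl]acetate
Product: 23 2-[(3S,4R,6S)-3-hydroxy-4,6-dimethyl-6-[(2R)-2-methyl-10-phenyldecyl]-1,2-dioxan-3-yl]acetic acid
Conditions: LiOH, THF/H2O (3:1), 0 °C; then cold 0.5 M HCl to pH 4
Reagents that add atoms: lithium hydroxide, [Li+].[OH-]
Why: Saponification of the methyl ester; neither peroxy carbon carries a hydrogen (no Kornblum–DeLaMare path), any transient ring opening gives only the doubly stabilised β-keto ester enolate, which shields C4, and on cold acidification the hemiketal should re-close to the thermodynamic (3S) anomer.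

**Compound list**

1 | (R)-citronellal, (3R)-3,7-dimethyloct-6-enal | C[C@H](CCC=C(C)C)CC=O | starting material
2 | (4R)-4,8-dimethylnon-7-en-2-ol (both C2 epimers) | C[C@H](CCC=C(C)C)CC(C)O | intermediate
3 | (4R)-4,8-dimethylnon-7-en-2-one | C[C@H](CCC=C(C)C)CC(C)=O | intermediate
4 | (4R)-4-methyl-6-oxoheptanal | C[C@H](CCC=O)CC(C)=O | intermediate
5 | (5-bromopentyl)benzene | BrCCCCCc1ccccc1 | starting material
6 | triphenyl(5-phenylpentyl)phosphonium bromide | [Br-].c1ccc(CCCCC[P+](c2ccccc2)(c2ccccc2)c2ccccc2)cc1 | intermediate
7 | triphenyl(5-phenylpentylidene)-λ5-phosphane (ylide) | c1ccc(CCCCC=P(c2ccccc2)(c2ccccc2)c2ccccc2)cc1 | intermediate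
8 | (4R,7Z)-4-methyl-12-phenyldodec-7-en-2-one | C[C@H](CC/C=C\CCCCc1ccccc1)CC(C)=O | intermediate
9 | (4R)-4-methyl-12-phenyldodecan-2-one | C[C@H](CCCCCCCCc1ccccc1)CC(C)=O | intermediate
10 | cyclopropyldiphenylsulfonium tetrafluoroborate | C1CC1[S+](c1ccccc1)c1ccccc1.F[B-](F)(F)F | starting material
11 | 2-methyl-2-[(2R)-2-methyl-10-phenyldecyl]-1-oxaspiro[2.2]pentane (both C2 epimers) | C[C@H](CCCCCCCCc1ccccc1)CC1(C)OC12CC2 | intermediate
12 | 2-methyl-2-[(2R)-2-methyl-10-phenyldecyl]cyclobutan-1-one (both C2 epimers) | C[C@H](CCCCCCCCc1ccccc1)CC1(C)CCC1=O | intermediate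
13 | SAMP hydrazone of 12, (2S)-2-(methoxymethyl)-N-{2-methyl-2-[(2R)-2-methyl-10-phenyldecyl]cyclobutylidene}pyrrolidin-1-amine | C[C@H](CCCCCCCCc1ccccc1)CC1(C)CCC1=NN1CCC[C@H]1COC | intermediate
14 | lithium azaenolate of 13 | [Li+].C[C@H](CCCCCCCCc1ccccc1)CC1(C)CC=C1[N-]N1CCC[C@H]1COC | intermediate
15 | SAMP hydrazone of 16, (2S)-N-{(4R)-2,4-dimethyl-2-[(2R)-2-methyl-10-phenyldecyl]cyclobutylidene}-2-(methoxymethyl)pyrrolidin-1-amine | C[C@H](CCCCCCCCc1ccccc1)CC1(C)C[C@@H](C)C1=NN1CCC[C@H]1COC | intermediate
16 | (4R)-2,4-dimethyl-2-[(2R)-2-methyl-10-phenyldecyl]cyclobutan-1-one (both C2 epimers) | C[C@H](CCCCCCCCc1ccccc1)CC1(C)C[C@@H](C)C1=O | intermediate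
17 | methyl acetate | CC(=O)OC | starting material
18 | lithium 1-methoxyethen-1-olate (lithium enolate of methyl acetate) | [Li+].[O-]C(=C)OC | intermediate
19 | methyl 2-[(4R)-1-hydroxy-2,4-dimethyl-2-[(2R)-2-methyl-10-phenyldecyl]cyclobutyl]acetate (mixture at C1 and C2) | C[C@H](CCCCCCCCc1ccccc1)CC1(C)C[C@@H](C)C1(O)CC(=O)OC | intermediate
20 | dioxygen | O=O | starting material
21 | methyl (4R,8R)-6-hydroperoxy-4,6,8-trimethyl-3-oxo-16-phenylhexadecanoate (both C6 epimers) | C[C@H](CCCCCCCCc1ccccc1)CC(C)(OO)C[C@@H](C)C(=O)CC(=O)OC | intermediate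
22 | methyl 2-[(3S,4R,6S)-3-hydroxy-4,6-dimethyl-6-[(2R)-2-methyl-10-phenyldecyl]-1,2-dioxan-3-yl]acetate | C[C@H](CCCCCCCCc1ccccc1)C[C@@]1(C)C[C@@H](C)[C@](O)(CC(=O)OC)OO1 | intermediate
23 | 2-[(3S,4R,6S)-3-hydroxy-4,6-dimethyl-6-[(2R)-2-methyl-10-phenyldecyl]-1,2-dioxan-3-yl]acetic acid | C[C@H](CCCCCCCCc1ccccc1)C[C@@]1(C)C[C@@H](C)[C@](O)(CC(=O)O)OO1 | target

Total step count: 13. Longest linear sequence: 12 steps (steps 1–3 and 5–13 from (R)-citronellal); step 4 is a one-step side branch.

**Steps most likely to fail**

1. Step 12 (ring expansion).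
   - What may go wrong: catalyst turnover may stall on the hindered tertiary alcohol. β-Scission may leak toward C4 or expel the CH2CO2Me radical. Cobalt may decompose the peroxy hemiketal once it has formed. The two C6 epimers may also be hard to separate.
   - Fallback: it sets out from 16 and returns at 22, and makes the C6 radical by hydrogen-atom transfer to an alkene instead of by ring scission. Ketone 16 is converted with NH2OH·HCl and pyridine into the cyclobutanone oxime F1. Beckmann fragmentation (TsCl, pyridine) breaks the bond to the quaternary carbon, which lies anti to the leaving group and gives a tertiary cation, to give the unsaturated nitrile F2. F2 is drawn as the 4-methylidene isomer; its double-bond isomers serve equally, because each places the Markovnikov radical on C6. A Blaise reaction (methyl bromoacetate, Zn, THF; aq. HCl) gives the γ,δ-unsaturated β-keto ester F3. Isayama–Mukaiyama hydroperoxysilylation (Co(acac)2, O2, Et3SiH, ClCH2CH2Cl) gives the tertiary triethylsilyl peroxide F4. Desilylation (Bu4NF buffered with AcOH) frees hydroperoxide 21, which closes to 22; the C6 epimers are again separated.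

2. Step 9 (azaenolate methylation, together with the hydrazone release in step 10).
   - What may go wrong: metalation of the hindered hydrazone may be incomplete. Facial selectivity may be eroded in the C2 epimer that is mismatched with the auxiliary. C4 may be partly epimerised during cleavage. The C4 epimers would lead to dioxanes that differ from the wanted one only in their relation to the remote C8 centre and would be very hard to remove.
   - Fallback: it sets out from 12 and returns at 16, and replaces auxiliary-controlled alkylation by catalyst-controlled hydrogenation. Direct α-methylenation of 12 (paraformaldehyde, diisopropylammonium trifluoroacetate, THF, reflux) gives the exocyclic enone 2-methyl-4-methylidene-2-[(2R)-2-methyl-10-phenyldecyl]cyclobutan-1-one F5. Asymmetric hydrogenation of the exocyclic C=C bond (H2, the Ru(OAc)2(BINAP) enantiomer that delivers (4R), chosen by a test reduction, MeOH) then sets C4 and gives 16. The reaction type is the one used for 2-alkylidene cycloalkanones.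

3. Step 13 (saponification).
   - What may go wrong: base may open the hemiketal, and the resulting β-keto acid may decarboxylate on acidification or undergo retro-Claisen cleavage; C4 may be lost by enolisation.
   - Fallback: it sets out from 16 and returns at 23, and changes the ester so that no base meets the peroxide. LiCH2CO2tBu (from tert-butyl acetate and LiN(iPr)2, THF, −78 °C) is added to 16 to give the tert-butyl ester cyclobutanol F6. The same Co(acac)2/O2 ring expansion and separation of the C6 epimers gives the tert-butyl ester dioxanol F7. Acidolysis (CF3CO2H/CH2Cl2, 0 °C, aqueous work-up) cleaves the ester to 23 and lets the hemiketal settle again at C3.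

Further compounds
F1 | step 12 | (4R)-2,4-dimethyl-2-[(2R)-2-methyl-10-phenyldecyl]cyclobutan-1-one oxime | C[C@H](CCCCCCCCc1ccccc1)CC1(C)C[C@@H](C)C1=NO
F2 | step 12 | (2R,6R)-2,6-dimethyl-4-methylidene-14-phenyltetradecanenitrile | C[C@H](CCCCCCCCc1ccccc1)CC(=C)C[C@@H](C)C#N
F3 | step 12 | methyl (4R,8R)-4,8-dimethyl-6-methylidene-3-oxo-16-phenylhexadecanoate | C[C@H](CCCCCCCCc1ccccc1)CC(=C)C[C@@H](C)C(=O)CC(=O)OC
F4 | step 12 | methyl (4R,8R)-4,6,8-trimethyl-3-oxo-16-phenyl-6-[(triethylsilyl)peroxy]hexadecanoate (both C6 epimers) | C[C@H](CCCCCCCCc1ccccc1)CC(C)(OO[Si](CC)(CC)CC)C[C@@H](C)C(=O)CC(=O)OC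
F5 | step 9 | 2-methyl-4-methylidene-2-[(2R)-2-methyl-10-phenyldecyl]cyclobutan-1-one | C[C@H](CCCCCCCCc1ccccc1)CC1(C)CC(=C)C1=O
F6 | step 13 | tert-butyl 2-[(4R)-1-hydroxy-2,4-dimethyl-2-[(2R)-2-methyl-10-phenyldecyl]cyclobutyl]acetate | C[C@H](CCCCCCCCc1ccccc1)CC1(C)C[C@@H](C)C1(O)CC(=O)OC(C)(C)C
F7 | step 13 | tert-butyl 2-[(3S,4R,6S)-3-hydroxy-4,6-dimethyl-6-[(2R)-2-methyl-10-phenyldecyl]-1,2-dioxan-3-yl]acetate | C[C@H](CCCCCCCCc1ccccc1)C[C@@]1(C)C[C@@H](C)[C@](O)(CC(=O)OC(C)(C)C)OO1
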